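**Plan**

- Retrosynthesis: both 2-hydroxy-1,4-benzoquinone rings are taken back to protected resorcinol rings. The two bonds from the outer side-chain CH2 to the 2-methoxyphenyl rings are cut next, then the two vinyl C=C bonds, and last the central ring–ring bond.
- Enabling feature: number each quinone ring with C1 and C4 as the carbonyl carbons, C2 bearing OH, C3 the methyl, C5 the bond to the other quinone ring and C6 the two-carbon side chain. The bond from the outer CH2 of the C6 chain to the anisole ring is then an unhindered sp3–sp2 bond, two atoms away from the tetra-ortho-substituted C5–C5' axis, so both arms can be attached late.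
- Forward: no ring is built. The pieces are joined in the order biaryl bond (Ullmann), two vinyl groups (Wittig), two anisole rings (hydroboration and B-alkyl Suzuki–Miyaura coupling). Acetal cleavage and oxidation with (KSO3)2NO then convert both resorcinol rings into hydroxyquinones.
- Stereochemistry: the target has no stereocentre. The C5–C5' axis is the only stereogenic element and arises in the Ullmann step as a racemate.

Key step: step 7

Remark: the target structure carries no axial descriptor, so the hindered biaryl axis is carried through as a racemate and no atropselective step is planned.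

**Route**

Step 1
Reactants: 1 3,5-dihydroxy-4-methylbenzoic acid
Product: 2 methoxymethyl 3,5-bis(methoxymethoxy)-4-methylbenzoate
Conditions: MOMCl (3.6 equiv), iPr2NEt (4.5 equiv), CH2Cl2, 0 °C to rt
Reagents that add atoms: chloromethyl methyl ether (MOMCl), COCCl
Why: Williamson-type O-alkylation, in which the amine deprotonates the acid and both phenols and the highly electrophilic α-chloro ether alkylates all three oxygens, should give two acetal ethers and a methoxymethyl ester that the next step removes reductively.

Step 2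
Reactants: 2 methoxymethyl 3,5-bis(methoxymethoxy)-4-methylbenzoate
Product: 3 [3,5-bis(methoxymethoxy)-4-methylphenyl]methanol
Conditions: LiAlH4 (1.5 equiv), THF, 0 °C to rt; aqueous NaOH work-up
Reagents that add atoms: none
Why: Hydride reduction of the ester with LiAlH4 should deliver the benzylic alcohol (the methoxymethanol fragment collapsing to formaldehyde and being reduced to methanol) while the acetal ethers, inert to hydride and base, stay in place.

Step 3
Reactants: 3 [3,5-bis(methoxymethoxy)-4-methylphenyl]methanol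
Product: 4 3,5-bis(methoxymethoxy)-4-methylbenzaldehyde
Conditions: activated MnO2 (10 equiv), CH2Cl2, rt
Reagents that add atoms: none
Why: Activated MnO2 is a neutral, chemoselective oxidant for benzylic alcohols that should stop at the aldehyde and leave the acid-labile acetal ethers untouched.

Step 4
Reactants: 4 3,5-bis(methoxymethoxy)-4-methylbenzaldehyde
Product: 5 2-bromo-3,5-bis(methoxymethoxy)-4-methylbenzaldehyde
Conditions: NBS (1.02 equiv), MeCN, 0 °C to rt, dark
Reagents that add atoms: N-bromosuccinimide (NBS), O=C1CCC(=O)N1Br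
Why: Electrophilic aromatic bromination with NBS in a polar solvent should give one regioisomer because the two free ring positions are equivalent, each ortho to one and para to the other alkoxy donor, while the bromine introduced slows a second substitution and the absence of acid spares the acetals.

Step 5
Reactants: 5 2-bromo-3,5-bis(methoxymethoxy)-4-methylbenzaldehyde (two molecules)
Product: 6 4,4',6,6'-tetrakis(methoxymethoxy)-5,5'-dimethyl-[1,1'-biphenyl]-2,2'-dicarbaldehyde (racemic axis)
Conditions: activated Cu powder (5 equiv), DMF, 150 °C, argon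
Reagents that add atoms: none
Why: Ullmann reductive homocoupling should work here because the ortho-formyl group activates the C–Br bond toward copper insertion and coordinates the arylcopper intermediate, a combination well precedented for tetra-ortho-substituted biaryl dialdehydes, and the neutral medium spares the acetal ethers.

Step 6
Reactants: 6 4,4',6,6'-tetrakis(methoxymethoxy)-5,5'-dimethyl-[1,1'-biphenyl]-2,2'-dicarbaldehyde; 7 methyltriphenylphosphonium bromide
Product: 8 2,2',4,4'-tetrakis(methoxymethoxy)-3,3'-dimethyl-6,6'-divinyl-1,1'-biphenyl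
Conditions: 7 (3 equiv), KOtBu (2.9 equiv), THF, 0 °C to rt
Reagents that add atoms: methyltriphenylphosphonium bromide (7), C[P+](c1ccccc1)(c1ccccc1)c1ccccc1.[Br-]
Why: Wittig methylenation with the non-stabilised ylide generated from 7 and KOtBu should convert both hindered aryl aldehydes into terminal vinyl groups, for which no alkene geometry arises.

Step 7
Reactants: 8 2,2',4,4'-tetrakis(methoxymethoxy)-3,3'-dimethyl-6,6'-divinyl-1,1'-biphenyl; 9 2-bromoanisole (two molecules)
Product: 11 2,2',4,4'-tetrakis(methoxymethoxy)-6,6'-bis[2-(2-methoxyphenyl)ethyl]-3,3'-dimethyl-1,1'-biphenyl, via bis(9-BBN) alkylborane 10 (not isolated)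
Conditions: 9-BBN (2.6 equiv), THF, 0 °C to rt; then 9 (2.5 equiv), Pd(dppf)Cl2 (10 mol %), 3 M aq NaOH, THF, 65 °C
Reagents that add atoms: 2-bromoanisole (9), COc1ccccc1Br
Why: 9-BBN adds syn across each vinyl group through a four-centre transition state with boron on the terminal carbon, giving the primary bis-alkylborane 10. 2-Bromoanisole then adds oxidatively to zerovalent palladium formed from Pd(dppf)Cl2, hydroxide activates the boron–palladium exchange so that the primary alkyl group transmetalates, and reductive elimination forms each CH2–aryl bond. The closest known reaction type is the hydroboration and B-alkyl Suzuki–Miyaura coupling of styrenes with aryl bromides. No ring closes and no stereocentre is created. The step needs terminal hydroboration, secured by the bulk of 9-BBN, and coupling faster than β-hydride elimination, secured by the wide bite angle of dppf. Both reacting carbons lie two atoms from the congested axis, and the acetal and aryl methyl ethers are inert to borane and aqueous base.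

Step 8
Reactants: 11 2,2',4,4'-tetrakis(methoxymethoxy)-6,6'-bis[2-(2-methoxyphenyl)ethyl]-3,3'-dimethyl-1,1'-biphenyl
Product: 12 6,6'-bis[2-(2-methoxyphenyl)ethyl]-3,3'-dimethyl-[1,1'-biphenyl]-2,2',4,4'-tetrol
Conditions: conc. HCl (6 equiv), MeOH/THF, 50 °C, degassed
Reagents that add atoms: none
Why: Acid-catalysed transacetalisation in methanol should cleave the four methoxymethyl ethers, methanol trapping the methoxymethyl cation as dimethoxymethane so that it does not alkylate the electron-rich rings, while the two aryl methyl ethers are stable to dilute HCl.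

Step 9
Reactants: 12 6,6'-bis[2-(2-methoxyphenyl)ethyl]-3,3'-dimethyl-[1,1'-biphenyl]-2,2',4,4'-tetrol
Product: 13 CNP0293637.0, the 5,5'-linked dimer of 2-hydroxy-3-methyl-6-[2-(2-methoxyphenyl)ethyl]-1,4-benzoquinone
Conditions: (KSO3)2NO (6 equiv), aq KH2PO4 buffer, acetone/H2O, 0 °C to rt
Reagents that add atoms: potassium nitrosodisulfonate (KSO3)2NO, [O]N(S(=O)(=O)[O-])S(=O)(=O)[O-].[K+].[K+]
Why: In this Teuber oxidation the phenoxyl radical formed in each ring is trapped by a second equivalent of (KSO3)2NO at the only free ring CH, which lies para to the hydroxyl flanked by the methyl group and the ring–ring bond, and loss of imidodisulfonate should give the 1,4-quinone with the other hydroxyl kept at C2 (reaction through the other phenol leads to the ortho-quinone tautomer of the same compound), whereas the anisole rings have no free OH and are inert.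

**Compound list**

1 | 3,5-dihydroxy-4-methylbenzoic acid | Cc1c(O)cc(cc1O)C(=O)O | starting material
2 | methoxymethyl 3,5-bis(methoxymethoxy)-4-methylbenzoate | COCOC(=O)c1cc(OCOC)c(C)c(OCOC)c1 | intermediate
3 | [3,5-bis(methoxymethoxy)-4-methylphenyl]methanol | COCOc1cc(CO)cc(OCOC)c1C | intermediate
4 | 3,5-bis(methoxymethoxy)-4-methylbenzaldehyde | COCOc1cc(C=O)cc(OCOC)c1C | intermediate
5 | 2-bromo-3,5-bis(methoxymethoxy)-4-methylbenzaldehyde | COCOc1cc(C=O)c(Br)c(OCOC)c1C | intermediate
6 | 4,4',6,6'-tetrakis(methoxymethoxy)-5,5'-dimethyl-[1,1'-biphenyl]-2,2'-dicarbaldehyde | COCOc1cc(C=O)c(-c2c(C=O)cc(OCOC)c(C)c2OCOC)c(OCOC)c1C | intermediate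
7 | methyltriphenylphosphonium bromide | C[P+](c1ccccc1)(c1ccccc1)c1ccccc1.[Br-] | starting material
8 | 2,2',4,4'-tetrakis(methoxymethoxy)-3,3'-dimethyl-6,6'-divinyl-1,1'-biphenyl | C=Cc1cc(OCOC)c(C)c(OCOC)c1-c1c(C=C)cc(OCOC)c(C)c1OCOC | intermediate
9 | 2-bromoanisole | COc1ccccc1Br | starting material
10 | 9,9'-{[4,4',6,6'-tetrakis(methoxymethoxy)-5,5'-dimethyl-[1,1'-biphenyl]-2,2'-diyl]di(ethane-2,1-diyl)}bis(9-borabicyclo[3.3.1]nonane) | COCOc1cc(CCB2C3CCCC2CCC3)c(-c2c(CCB3C4CCCC3CCC4)cc(OCOC)c(C)c2OCOC)c(OCOC)c1C | intermediate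
11 | 2,2',4,4'-tetrakis(methoxymethoxy)-6,6'-bis[2-(2-methoxyphenyl)ethyl]-3,3'-dimethyl-1,1'-biphenyl | COCOc1cc(CCc2ccccc2OC)c(-c2c(CCc3ccccc3OC)cc(OCOC)c(C)c2OCOC)c(OCOC)c1C | intermediate
12 | 6,6'-bis[2-(2-methoxyphenyl)ethyl]-3,3'-dimethyl-[1,1'-biphenyl]-2,2',4,4'-tetrol | Cc1c(O)cc(CCc2ccccc2OC)c(-c2c(CCc3ccccc3OC)cc(O)c(C)c2O)c1O | intermediate
13 | CNP0293637.0, 4,4'-dihydroxy-2,2'-bis[2-(2-methoxyphenyl)ethyl]-5,5'-dimethyl-[1,1'-bi(cyclohexa-1,4-dien-1-yl)]-3,3',6,6'-tetrone | COc1ccccc1CCC1=C(C2=C(CCc3ccccc3OC)C(=O)C(O)=C(C)C2=O)C(=O)C(C)=C(O)C1=O | target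

**Count and risks**

Total step count: 9. Longest linear sequence: 9 steps (1 to 13).

Steps most likely to fail:

Step 5 (Ullmann coupling). Reductive loss of bromine and thermal breakdown of the aldehyde may outrun the slow formation of a tetra-ortho-substituted axis. The fallback sets out from bromide 5. Part of it would be converted by Miyaura borylation (B2pin2, Pd(dppf)Cl2, KOAc, dioxane, 90 °C) into 3,5-bis(methoxymethoxy)-4-methyl-2-(4,4,5,5-tetramethyl-1,3,2-dioxaborolan-2-yl)benzaldehyde F1. This would be joined to a second portion of 5 by Suzuki–Miyaura cross-coupling (Pd(OAc)2, SPhos, K3PO4, toluene/H2O, 100 °C), and the route is rejoined at dialdehyde 6.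

Step 7 (double hydroboration and B-alkyl coupling). Only one arm may couple, or the alkylborane may be lost by protodeboronation or β-hydride elimination while oxidative addition of the electron-rich, ortho-substituted bromide lags. The fallback sets out from divinyl biaryl 8 and 2-bromoanisole 9 and makes the same two carbon–aryl bonds at the alkene oxidation level. A twofold Mizoroki–Heck arylation (Pd(OAc)2, P(o-tol)3, Et3N, DMF, 110 °C) would give 2,2',4,4'-tetrakis(methoxymethoxy)-6,6'-bis[(E)-2-(2-methoxyphenyl)ethenyl]-3,3'-dimethyl-1,1'-biphenyl F2. Hydrogenation (H2, Pd/C, EtOAc, rt) would rejoin the route at 11.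

Step 9 (twofold oxidation with (KSO3)2NO). Oxidation of the second ring may stall, phenoxyl radicals may couple with each other, and the lipophilic tetraphenol may dissolve poorly in the aqueous buffer. The fallback sets out from 11 and brings in the missing oxygen before deprotection:
- NBS (2 equiv, MeCN, 0 °C) should brominate the single free CH of each central ring, which is far more activated than the anisole rings, to give 5,5'-dibromo-2,2',4,4'-tetrakis(methoxymethoxy)-6,6'-bis[2-(2-methoxyphenyl)ethyl]-3,3'-dimethyl-1,1'-biphenyl F3.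
- Palladium-catalysed hydroxylation (Pd2(dba)3, tBuXPhos, KOH, dioxane/H2O, 100 °C) would give 4,4',6,6'-tetrakis(methoxymethoxy)-2,2'-bis[2-(2-methoxyphenyl)ethyl]-5,5'-dimethyl-[1,1'-biphenyl]-3,3'-diol F4.
- HCl in MeOH would free 6,6'-bis[2-(2-methoxyphenyl)ethyl]-3,3'-dimethyl-[1,1'-biphenyl]-2,2',4,4',5,5'-hexol F5.
- Ag2O (acetone, rt) would oxidise each 1,2,4-trihydroxybenzene ring to the hydroxyquinone, rejoining the route at 13.

Further compounds
F1 | step 5 | 3,5-bis(methoxymethoxy)-4-methyl-2-(4,4,5,5-tetramethyl-1,3,2-dioxaborolan-2-yl)benzaldehyde | COCOc1cc(C=O)c(B2OC(C)(C)C(C)(C)O2)c(OCOC)c1C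
F2 | step 7 | 2,2',4,4'-tetrakis(methoxymethoxy)-6,6'-bis[(E)-2-(2-methoxyphenyl)ethenyl]-3,3'-dimethyl-1,1'-biphenyl | COCOc1cc(/C=C/c2ccccc2OC)c(-c2c(/C=C/c3ccccc3OC)cc(OCOC)c(C)c2OCOC)c(OCOC)c1C
F3 | step 9 | 5,5'-dibromo-2,2',4,4'-tetrakis(methoxymethoxy)-6,6'-bis[2-(2-methoxyphenyl)ethyl]-3,3'-dimethyl-1,1'-biphenyl | COCOc1c(Br)c(CCc2ccccc2OC)c(-c2c(CCc3ccccc3OC)c(Br)c(OCOC)c(C)c2OCOC)c(OCOC)c1C
F4 | step 9 | 4,4',6,6'-tetrakis(methoxymethoxy)-2,2'-bis[2-(2-methoxyphenyl)ethyl]-5,5'-dimethyl-[1,1'-biphenyl]-3,3'-diol | COCOc1c(O)c(CCc2ccccc2OC)c(-c2c(CCc3ccccc3OC)c(O)c(OCOC)c(C)c2OCOC)c(OCOC)c1C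
F5 | step 9 | 6,6'-bis[2-(2-methoxyphenyl)ethyl]-3,3'-dimethyl-[1,1'-biphenyl]-2,2',4,4',5,5'-hexol | Cc1c(O)c(O)c(CCc2ccccc2OC)c(-c2c(CCc3ccccc3OC)c(O)c(O)c(C)c2O)c1O
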